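Lignan numbering: C8 is the hydroxylated bridgehead, C8' the CH bridgehead, C7/C9 the ArCH/CH2 on C8, C7'/C9' those on C8'; ring A = C7'–O–C9–C8–C8', ring B = C7–O–C9'–C8'–C8; Ar = 3,5-dimethoxy-4-(triisopropylsilyloxy)phenyl.
Retrosynthesis: after removal of the two silyl groups, ring B is cut at C7–O and at C7–aryl (back to a C7 lactone), the C8 hydroxyl is taken off (enolate oxidation), and ring A is then cut at C7'–O and C9–C8.
That last cut is possible because ring A is formaldehyde (O and C9) joined to the three-carbon unit C7'–C8'–C8, in which C7' carries a cation-stabilising aryl group and C8 is alpha to the C7 carbonyl; this is the pattern of a donor–acceptor cyclopropane.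
Forward: aryl bromide, Z-arylallyl diazoacetate, cyclopropane fused to the ring-B lactone, ring A by (3+2) annulation with formaldehyde, C8 hydroxylation, second aryl group on C7, ring B by benzylic cation closure, desilylation.
Stereochemistry: the Rh2(5R-MEPY)4 cyclopropanation of the Z alkene fixes C8' and the endo aryl group; the annulation sets C7' by inversion and C8 by cis ring fusion; the C8 hydroxyl can only enter cis to H8'; C7 is set in the kinetically exo-selective closure of ring B.

Key step: step 6

Assumption: Rh2(5R-MEPY)4 (MEPY = methyl 2-oxopyrrolidine-5-carboxylate) is taken to show the same sense of induction with the Z-aryl substrate as with simple allylic diazoacetates, giving the (1S,5R) ring fusion; if the sense proves opposite, Rh2(5S-MEPY)4 is used with no other change.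

Step 1
Reactants: 1 4-bromo-2,6-dimethoxyphenol
Product: 2 (4-bromo-2,6-dimethoxyphenoxy)triisopropylsilane (ArBr)
Conditions: i-Pr3SiCl, imidazole, DMF, rt to 40 °C
Reagents that add atoms: triisopropylsilyl chloride, CC(C)[Si](Cl)(C(C)C)C(C)C
Why: Imidazole-mediated silylation of a phenol is routine, and the bulky triisopropylsilyl ether is chosen because it has to survive a Lewis acid at 50 °C, KN(SiMe3)2 and an aryllithium yet still falls to fluoride at the end.

Step 2
Reactants: 2 ArBr; 3 propargyl alcohol
Product: 4 3-Ar-prop-2-yn-1-ol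
Conditions: Pd(PhCN)2Cl2 (3 mol %), [(t-Bu)3PH]BF4 (6 mol %), CuI (2 mol %), i-Pr2NH, 1,4-dioxane, rt to 45 °C
Reagents that add atoms: none
Why: Sonogashira coupling, in which the bulky electron-rich phosphine lets the electron-rich aryl bromide undergo oxidative addition near room temperature while the free propargylic hydroxyl and the silyl ether are left alone.

Step 3
Reactants: 4 3-Ar-prop-2-yn-1-ol
Product: 5 (Z)-3-Ar-prop-2-en-1-ol
Conditions: H2 (1 atm), Pd/CaCO3 poisoned with Pb(OAc)2, quinoline, EtOAc, rt
Reagents that add atoms: none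
Why: Lindlar-type semihydrogenation delivers both hydrogens to one face of the alkyne on the lead-poisoned palladium surface and so should give the Z alkene, with quinoline holding back over-reduction.

Step 4
Reactants: 5 (Z)-3-Ar-prop-2-en-1-ol
Product: 7 (Z)-3-Ar-prop-2-en-1-yl diazoacetate, via glyoxylate tosylhydrazone ester 6 (not isolated)
Conditions: TsNHN=CHCOCl, PhNMe2, CH2Cl2, 0 °C; then Et3N, 0 °C to rt
Reagents that add atoms: glyoxylic acid chloride p-toluenesulfonylhydrazone, Cc1ccc(cc1)S(=O)(=O)NN=CC(Cl)=O
Why: Acylation of the alcohol by the acid chloride followed by triethylamine-induced loss of sulfinate from the tosylhydrazone (Bamford–Stevens-type elimination) is the standard one-flask diazoacetate synthesis and is mild enough to leave the Z alkene and the aryl silyl ether intact.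

Step 5
Reactants: 7 (Z)-3-Ar-prop-2-en-1-yl diazoacetate
Product: 8 (1S,5R,6S)-6-Ar-3-oxabicyclo[3.1.0]hexan-2-one (aryl endo, cis to the lactone ring)
Conditions: Rh2(5R-MEPY)4 (1 mol %), CH2Cl2, reflux, slow addition of 7
Reagents that add atoms: none
Why: Intramolecular cyclopropanation by the rhodium carbene is a stereospecific syn addition, so the Z geometry places the aryl group endo, while the chiral carboxamidate ligands choose the alkene face and thereby set C8', C8 and C7' in one event, Z-allylic diazoacetates being the substrate class this catalyst family handles best.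

Step 6
Reactants: 8 (1S,5R,6S)-6-Ar-3-oxabicyclo[3.1.0]hexan-2-one; 9 formaldehyde (charged as paraformaldehyde)
Product: 10 (1R,5R,6S)-6-Ar-3,7-dioxabicyclo[3.3.0]octan-2-one (ring A complete, ring B as the C7 lactone, aryl exo)
Conditions: (CH2O)n (5 equiv), Sc(OTf)3 (20 mol %), 4 Å MS, ClCH2CH2Cl–(CF3)2CHOH (9:1), 50 °C
Reagents that add atoms: none
Why: Proposed new method: Sc(OTf)3 on the lactone carbonyl polarises the C7'–C8 bond, the one cyclopropane bond that is both benzylic to the oxygenated arene and aligned with the C=O π* orbital of the rigid bicycle, so that formaldehyde oxygen (or a hemiformal end group that then sheds its chain) attacks C7' from the rear and leaves a scandium lactone enolate tethered to an O-alkylated formaldehyde cation; the enolate carbon C8 then bonds to C9 in an intramolecular aldol-type step. The closest known reaction type is the Lewis-acid (3+2) annulation of 2-arylcyclopropane-1,1-diesters with aldehydes to tetrahydrofurans, from which this differs in having a single acceptor and formaldehyde as partner; the hydrogen-bond-donating fluoro alcohol co-solvent is added to make up for the weaker activation. Ring A closes in a 5-(enolexo)-endo-trig attack on the C=O+ bond, the mode that operates in those annulations and in Prins-type closures. C7' is set by inversion at the cyclopropane carbon, which turns the endo aryl group of 8 into the exo aryl group of 10 (trans to C9'), and C8 is set by the ring fusion, since the bicyclo[3.3.0] system can only close cis to the untouched C8'–H. The step needs cleavage of C7'–C8 in preference to the other two ring bonds and closure faster than proton loss from C8' or capture by the arene; the push–pull character of that bond, the strain of the bicyclo[3.1.0] lactone and the short tether should secure this, and should free ionisation intervene the exo aryl position is still the favoured one.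

Step 7
Reactants: 10 (1R,5R,6S)-6-Ar-3,7-dioxabicyclo[3.3.0]octan-2-one
Product: 12 (1S,5R,6S)-1-hydroxy-6-Ar-3,7-dioxabicyclo[3.3.0]octan-2-one, via potassium lactone enolate 11 (not isolated)
Conditions: KN(SiMe3)2, THF, −78 °C; then 3-phenyl-2-(phenylsulfonyl)oxaziridine, −78 °C; aq NH4Cl
Reagents that add atoms: 3-phenyl-2-(phenylsulfonyl)oxaziridine, O=S(=O)(c1ccccc1)N1OC1c1ccccc1
Why: Davis oxidation of the potassium lactone enolate, in which the C9–O bond lies near the nodal plane of the enolate so that β-elimination of the ring-A oxygen should be slow at −78 °C, and oxygen can only be delivered cis to H8' because the alternative would be a trans-fused bicyclo[3.3.0]octane, so the hydroxyl takes the place of H8.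

Step 8
Reactants: 12 (1S,5R,6S)-1-hydroxy-6-Ar-3,7-dioxabicyclo[3.3.0]octan-2-one; 2 ArBr
Product: 14 (1S,5R,6S)-2,6-di-Ar-3,7-dioxabicyclo[3.3.0]octane-1,2-diol (C7 hemiketal as both epimers), via aryllithium 13 (not isolated)
Conditions: 2 (2.4 equiv), n-BuLi (2.3 equiv), THF, −78 °C; then 12, −78 °C; aq NH4Cl
Reagents that add atoms: none
Why: Bromine–lithium exchange gives the aryllithium, one equivalent of which deprotonates the tertiary alcohol while a second adds to the C7 lactone carbonyl to give a lithium hemiketalate that is stable at −78 °C and therefore should not accept a further aryl group.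

Step 9
Reactants: 14 C7 hemiketal
Product: 15 (3S,4R,5S)-5-Ar-3-[Ar(hydroxy)methyl]-4-(hydroxymethyl)oxolan-3-ol (ring A intact, both C7 carbinol epimers)
Conditions: NaBH4, MeOH–THF, 0 °C to rt
Reagents that add atoms: none
Why: Borohydride reduction of the open hydroxy ketone tautomer of the hemiketal gives the benzylic carbinol, whose configuration at C7 does not matter because that centre is ionised in the next step.

Step 10
Reactants: 15 triol
Product: 16 (1S,2R,5R,6S)-2,6-di-Ar-3,7-dioxabicyclo[3.3.0]octan-1-ol (bis-silyl ether of the target)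
Conditions: camphor-10-sulfonic acid (10 mol %), CH2Cl2, −20 to 0 °C
Reagents that add atoms: none
Why: Acid-catalysed SN1 cycloetherification, the classical ring closure of furofuran lignans, in which the C7 carbinol ionises to a benzylic cation stabilised by the para oxygen and is captured by the primary C9' hydroxyl in a 5-exo closure of ring B that is necessarily cis-fused, the aryl group settling kinetically on the convex face, cis to the C8 hydroxyl and away from ring A, which sets C7.

Step 11
Reactants: 16 bis-silyl ether
Product: 17 8-hydroxysyringaresinol, (1S,2R,5R,6S)-2,6-bis(4-hydroxy-3,5-dimethoxyphenyl)-3,7-dioxabicyclo[3.3.0]octan-1-ol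
Conditions: Bu4NF, AcOH, THF, 0 °C
Reagents that add atoms: none
Why: Fluoride cleaves both aryl silyl ethers, and acetic acid buffering keeps the liberated syringyl phenols from standing as oxidation-prone phenoxides, the furofuran core and the tertiary alcohol being inert.

Compound list
1 | 4-bromo-2,6-dimethoxyphenol | COc1cc(Br)cc(OC)c1O | starting material
2 | (4-bromo-2,6-dimethoxyphenoxy)triisopropylsilane (ArBr) | COc1cc(Br)cc(OC)c1O[Si](C(C)C)(C(C)C)C(C)C | intermediate
3 | propargyl alcohol | OCC#C | starting material
4 | 3-Ar-prop-2-yn-1-ol | COc1cc(C#CCO)cc(OC)c1O[Si](C(C)C)(C(C)C)C(C)C | intermediate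
5 | (Z)-3-Ar-prop-2-en-1-ol | COc1cc(/C=C\CO)cc(OC)c1O[Si](C(C)C)(C(C)C)C(C)C | intermediate
6 | (Z)-3-Ar-prop-2-en-1-yl glyoxylate p-toluenesulfonylhydrazone (not isolated) | COc1cc(/C=C\COC(=O)C=NNS(=O)(=O)c2ccc(C)cc2)cc(OC)c1O[Si](C(C)C)(C(C)C)C(C)C | intermediate
7 | (Z)-3-Ar-prop-2-en-1-yl diazoacetate | COc1cc(/C=C\COC(=O)C=[N+]=[N-])cc(OC)c1O[Si](C(C)C)(C(C)C)C(C)C | intermediate
8 | (1S,5R,6S)-6-Ar-3-oxabicyclo[3.1.0]hexan-2-one, aryl endo | O=C1OC[C@@H]2[C@H](c3cc(OC)c(O[Si](C(C)C)(C(C)C)C(C)C)c(OC)c3)[C@H]12 | intermediate
9 | formaldehyde (charged as paraformaldehyde) | C=O | starting material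
10 | (1R,5R,6S)-6-Ar-3,7-dioxabicyclo[3.3.0]octan-2-one | COc1cc([C@H]2OC[C@@H]3C(=O)OC[C@H]23)cc(OC)c1O[Si](C(C)C)(C(C)C)C(C)C | intermediate
11 | potassium enolate of 10 (not isolated) | COc1cc([C@H]2OCC3=C([O-])OC[C@H]23)cc(OC)c1O[Si](C(C)C)(C(C)C)C(C)C.[K+] | intermediate
12 | (1S,5R,6S)-1-hydroxy-6-Ar-3,7-dioxabicyclo[3.3.0]octan-2-one | COc1cc([C@H]2OC[C@]3(O)C(=O)OC[C@H]23)cc(OC)c1O[Si](C(C)C)(C(C)C)C(C)C | intermediate
13 | [3,5-dimethoxy-4-(triisopropylsilyloxy)phenyl]lithium (not isolated) | [Li]c1cc(OC)c(O[Si](C(C)C)(C(C)C)C(C)C)c(OC)c1 | intermediate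
14 | (1S,5R,6S)-2,6-di-Ar-3,7-dioxabicyclo[3.3.0]octane-1,2-diol, hemiketal at C7 (both epimers, in equilibrium with the open C7 ketone) | COc1cc([C@H]2OC[C@]3(O)C(O)(c4cc(OC)c(O[Si](C(C)C)(C(C)C)C(C)C)c(OC)c4)OC[C@H]23)cc(OC)c1O[Si](C(C)C)(C(C)C)C(C)C | intermediate
15 | (3S,4R,5S)-5-Ar-3-[Ar(hydroxy)methyl]-4-(hydroxymethyl)oxolan-3-ol (both C7 carbinol epimers) | COc1cc([C@H]2OC[C@](O)(C(O)c3cc(OC)c(O[Si](C(C)C)(C(C)C)C(C)C)c(OC)c3)[C@@H]2CO)cc(OC)c1O[Si](C(C)C)(C(C)C)C(C)C | intermediate
16 | (1S,2R,5R,6S)-2,6-di-Ar-3,7-dioxabicyclo[3.3.0]octan-1-ol | COc1cc([C@H]2OC[C@]3(O)[C@@H](c4cc(OC)c(O[Si](C(C)C)(C(C)C)C(C)C)c(OC)c4)OC[C@H]23)cc(OC)c1O[Si](C(C)C)(C(C)C)C(C)C | intermediate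
17 | 8-hydroxysyringaresinol, (1S,2R,5R,6S)-2,6-bis(4-hydroxy-3,5-dimethoxyphenyl)-3,7-dioxabicyclo[3.3.0]octan-1-ol | COc1cc([C@H]2OC[C@]3(O)[C@@H](c4cc(OC)c(O)c(OC)c4)OC[C@H]23)cc(OC)c1O | target

Total step count: 11.
Longest linear sequence: 11 steps (1 to 17); aryl bromide 2 is drawn on a second time in step 8.

Steps most likely to fail

Step 6 (the proposed annulation). The single lactone acceptor may not polarise the C7'–C8 bond enough for the weakly nucleophilic formaldehyde oxygen to open it. Alternatively the ring may open to a free benzylic cation that loses the C8' proton or is captured by its own arene before the enolate closes. The fallback uses known reactions, sets out from 8 and returns at 10, making the two bonds one after the other. Acid-catalysed hydrolytic opening of the cyclopropane at the benzylic carbon (TfOH cat., (CF3)2CHOH–H2O, rt) is the known solvolytic opening of aryl cyclopropanes carrying one acceptor and should proceed with inversion, giving the benzylic alcohol (4R)-4-[(S)-hydroxy(Ar)methyl]oxolan-2-one F1. MOMCl and i-Pr2NEt convert it into the methoxymethyl ether F2. LiN(SiMe3)2 and Me3SiCl at −78 °C give the silyl ketene acetal F3. Catalytic Me3SiOTf in CH2Cl2 at −78 °C then ionises the methoxymethyl group to the same O-alkylated formaldehyde cation, which the ketene acetal carbon C8 captures in an intramolecular Mukaiyama-type acetal alkylation to give 10, cis-fused by necessity. If the opening is not fully invertive, the C7' epimers are separated at F1.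

Step 10 (closure of ring B). The C7 cation may be captured with poor facial selectivity, the ring-A benzylic ether may ionise and epimerise at C7', or a 1,2-shift from the neighbouring carbinol carbon C8 may compete with ring closure. The fallback sets out from 15 and returns at 17 by reversing the order of the last two operations. Bu4NF with AcOH first frees both phenols to give the pentahydroxy compound (3S,4R,5S)-5-(4-hydroxy-3,5-dimethoxyphenyl)-3-[hydroxy(4-hydroxy-3,5-dimethoxyphenyl)methyl]-4-(hydroxymethyl)oxolan-3-ol F4. With the para hydroxyl free, the C7 carbinol loses water to a neutral p-quinone methide under very mild acid (pyridinium p-toluenesulfonate, MeCN, rt). Intramolecular 1,6-addition of the C9' hydroxyl, the known quinone-methide closure of furofuran lignans, then gives 17 directly.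

Step 8 (aryl addition to the lactone). Addition may stall because the neighbouring lithium alkoxide shields the hindered C7 carbonyl, or premature collapse of the hemiketalate may allow a second aryl group to add. The fallback sets out from 12 and returns at 15. i-Bu2AlH (CH2Cl2, −78 °C) reduces the lactone to the lactol (1S,5R,6S)-6-Ar-3,7-dioxabicyclo[3.3.0]octane-1,2-diol F5. An excess of aryllithium 13 then adds to its open hydroxy aldehyde form, the standard lactol-plus-aryl-organometallic entry to furofuran diols, to give triol 15 directly. Over-addition cannot occur and the borohydride step is no longer needed.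

Further compounds
F1 | step 6 | (4R)-4-[(S)-hydroxy(Ar)methyl]oxolan-2-one | COc1cc([C@@H](O)[C@@H]2CC(=O)OC2)cc(OC)c1O[Si](C(C)C)(C(C)C)C(C)C
F2 | step 6 | (4R)-4-[(S)-(methoxymethoxy)(Ar)methyl]oxolan-2-one | COc1cc([C@@H](OCOC)[C@@H]2CC(=O)OC2)cc(OC)c1O[Si](C(C)C)(C(C)C)C(C)C
F3 | step 6 | trimethylsilyl ketene acetal of F2, (4R)-4-[(S)-(methoxymethoxy)(Ar)methyl]-2-(trimethylsilyloxy)-4,5-dihydrofuran | COc1cc([C@@H](OCOC)[C@@H]2C=C(O[Si](C)(C)C)OC2)cc(OC)c1O[Si](C(C)C)(C(C)C)C(C)C
F4 | step 10 | (3S,4R,5S)-5-(4-hydroxy-3,5-dimethoxyphenyl)-3-[hydroxy(4-hydroxy-3,5-dimethoxyphenyl)methyl]-4-(hydroxymethyl)oxolan-3-ol (both C7 carbinol epimers) | COc1cc([C@H]2OC[C@](O)(C(O)c3cc(OC)c(O)c(OC)c3)[C@@H]2CO)cc(OC)c1O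
F5 | step 8 | (1S,5R,6S)-6-Ar-3,7-dioxabicyclo[3.3.0]octane-1,2-diol (C7 lactol, both epimers) | COc1cc([C@H]2OC[C@]3(O)C(O)OC[C@H]23)cc(OC)c1O[Si](C(C)C)(C(C)C)C(C)C
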